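**Retrosynthetic overview**
1. Target 18 ⇐ neutral hydrogenolysis (benzyl ether, benzyl ester) and acidic desilylation of the protected (S)-ketone 16; no base is used once the ketone exists.
2. 16 ⇐ Dess–Martin oxidation of the benzylic carbinol of mono-TBS diol 15 ⇐ diol 14 ⇐ reductive removal of the auxiliary from syn aldol adduct 13.
3. Key C–C disconnection: the C(benzylic)–C(OAr) bond of 13 ⇐ intermolecular Evans boron aldol of aryloxyacetyl imide 10 (ring B fragment) with O-benzylsyringaldehyde 2 (ring A fragment); this sets the aryloxy-bearing stereocentre.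
4. 10 ⇐ syringic acid 3 + tert-butyl bromoacetate 5 + (R)-4-benzyl-oxazolidinone 8; 2 ⇐ syringaldehyde 1.
5. No ring is formed: both benzene rings are bought (1 and 3), and the oxazolidinone ring of 8 is bought and recovered.

Assumption: the target centre is (S) by CIP analysis of the given SMILES; benzyl bromide and TBSCl are treated as reagents and not numbered.

**Route**

Step 1
Reactants: 1 syringaldehyde
Product: 2 4-(benzyloxy)-3,5-dimethoxybenzaldehyde
Conditions: BnBr, K2CO3, DMF, 60 °C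
Reagents that add atoms: benzyl bromide, BrCc1ccccc1
Why: Williamson ether synthesis; the phenoxide, acidified by the para-formyl group, displaces bromide from the benzylic halide (SN2).

Step 2
Reactants: 3 syringic acid
Product: 4 benzyl 4-hydroxy-3,5-dimethoxybenzoate
Conditions: BnBr (1.05 equiv), KHCO3, DMF, 40 °C
Reagents that add atoms: benzyl bromide, BrCc1ccccc1
Why: Chemoselective carboxylate O-alkylation (SN2 esterification); KHCO3 deprotonates the acid but not the hindered phenol, so only the ester forms.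

Step 3
Reactants: 4 benzyl 4-hydroxy-3,5-dimethoxybenzoate; 5 tert-butyl bromoacetate
Product: 6 benzyl 4-(2-tert-butoxy-2-oxoethoxy)-3,5-dimethoxybenzoate
Conditions: K2CO3, DMF, 50 °C
Reagents that add atoms: none
Why: Williamson etherification with a highly reactive α-bromo ester, which overcomes the di-ortho-methoxy hindrance of the phenoxide.

Step 4
Reactants: 6 benzyl 4-(2-tert-butoxy-2-oxoethoxy)-3,5-dimethoxybenzoate
Product: 7 2-{4-[(benzyloxy)carbonyl]-2,6-dimethoxyphenoxy}acetic acid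
Conditions: TFA/CH2Cl2 (1:3), rt
Reagents that add atoms: none
Why: Acidolysis of the tert-butyl ester (E1 loss of isobutene) leaves the benzyl ester and aryl ethers untouched.

Step 5
Reactants: 7 2-{4-[(benzyloxy)carbonyl]-2,6-dimethoxyphenoxy}acetic acid; 8 (4R)-4-benzyl-1,3-oxazolidin-2-one
Product: 10 benzyl 4-{2-[(4R)-4-benzyl-2-oxo-1,3-oxazolidin-3-yl]-2-oxoethoxy}-3,5-dimethoxybenzoate, via mixed pivalic anhydride 9 (not isolated)
Conditions: PivCl, Et3N, THF, −20 → 0 °C; then LiCl, 8, rt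
Reagents that add atoms: none
Why: N-acylation of the oxazolidinone through a mixed anhydride (LiCl/Et3N activation); the nucleophile attacks the unhindered aryloxyacetyl carbonyl, not the pivaloyl one.

Step 6
Reactants: 10 benzyl 4-{2-[(4R)-4-benzyl-2-oxo-1,3-oxazolidin-3-yl]-2-oxoethoxy}-3,5-dimethoxybenzoate; 2 4-(benzyloxy)-3,5-dimethoxybenzaldehyde
Product: 13 (4R)-4-benzyl-3-[(2R,3S)-3-[4-(benzyloxy)-3,5-dimethoxyphenyl]-2-{4-[(benzyloxy)carbonyl]-2,6-dimethoxyphenoxy}-3-hydroxypropanoyl]-1,3-oxazolidin-2-one, via dibutylboron Z-enolate 11 (not isolated), via dibutylboron aldolate 12 (not isolated)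
Conditions: Bu2BOTf, iPr2NEt, CH2Cl2, 0 °C; then 2, −78 → 0 °C; then pH 7 phosphate buffer, MeOH, 30% H2O2, 0 °C
Reagents that add atoms: none
Why: Evans syn aldol; soft enolisation gives the Z-boron enolate, which adds through a closed Zimmerman–Traxler chair on the face opposite the auxiliary benzyl group, setting C2 as R (the S centre of the target once CIP priorities change) and C3 as S.

Step 7
Reactants: 13 the syn aldol adduct named in step 6
Product: 14 benzyl 4-{[(1S,2S)-1-[4-(benzyloxy)-3,5-dimethoxyphenyl]-1,3-dihydroxypropan-2-yl]oxy}-3,5-dimethoxybenzoate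
Conditions: NaBH4, THF/H2O (4:1), 0 °C → rt
Reagents that add atoms: none
Why: Reductive cleavage of the N-acyl oxazolidinone (hydride attack at the activated exocyclic carbonyl) gives the primary alcohol and free auxiliary; NaBH4 leaves the benzyl benzoate alone and does not touch the aryloxy-bearing centre.

Step 8
Reactants: 14 the 1,3-diol named in step 7
Product: 15 benzyl 4-{[(1S,2S)-1-[4-(benzyloxy)-3,5-dimethoxyphenyl]-3-[(tert-butyldimethylsilyl)oxy]-1-hydroxypropan-2-yl]oxy}-3,5-dimethoxybenzoate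
Conditions: TBSCl (1.1 equiv), imidazole, CH2Cl2, 0 °C
Reagents that add atoms: tert-butyldimethylsilyl chloride, CC(C)(C)[Si](C)(C)Cl
Why: Sterically controlled silylation; the primary hydroxyl reacts far faster than the secondary benzylic hydroxyl flanked by the bulky aryloxy group.

Step 9
Reactants: 15 the mono-TBS ether named in step 8
Product: 16 benzyl 4-{[(2S)-1-[4-(benzyloxy)-3,5-dimethoxyphenyl]-3-[(tert-butyldimethylsilyl)oxy]-1-oxopropan-2-yl]oxy}-3,5-dimethoxybenzoate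
Conditions: Dess–Martin periodinane, CH2Cl2, 0 °C → rt; cold aq. Na2S2O3/NaHCO3 work-up
Reagents that add atoms: none
Why: Dess–Martin oxidation is non-basic, so the carbinol centre is removed on purpose while the adjacent aryloxy-bearing centre is not enolised and stays S.

Step 10
Reactants: 16 the silyl-protected ketone named in step 9
Product: 17 benzyl 4-{[(2S)-1-[4-(benzyloxy)-3,5-dimethoxyphenyl]-3-hydroxy-1-oxopropan-2-yl]oxy}-3,5-dimethoxybenzoate
Conditions: HF·pyridine, THF, 0 °C → rt (polypropylene vessel)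
Reagents that add atoms: none
Why: Fluoride-driven Si–O cleavage in an acidic medium avoids the base-promoted epimerisation, retro-aldol and β-elimination open to this β-hydroxy ketone.

Step 11
Reactants: 17 the dibenzyl-protected hydroxy ketone named in step 10
Product: 18 4-{[(2S)-3-hydroxy-1-(4-hydroxy-3,5-dimethoxyphenyl)-1-oxopropan-2-yl]oxy}-3,5-dimethoxybenzoic acid (CNP0511559.2)
Conditions: H2 (1 atm), 10% Pd/C, EtOAc, rt, stopped at full conversion
Reagents that add atoms: none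
Why: Catalytic hydrogenolysis cleaves the benzyl ether and benzyl ester under neutral conditions; the electron-rich aryl ketone is not reduced at 1 atm and the stereocentre is untouched.

**Compound list**
1 | syringaldehyde (4-hydroxy-3,5-dimethoxybenzaldehyde) | COc1cc(C=O)cc(OC)c1O | starting material
2 | 4-(benzyloxy)-3,5-dimethoxybenzaldehyde | COc1cc(C=O)cc(OC)c1OCc1ccccc1 | intermediate
3 | syringic acid (4-hydroxy-3,5-dimethoxybenzoic acid) | COc1cc(C(=O)O)cc(OC)c1O | starting material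
4 | benzyl 4-hydroxy-3,5-dimethoxybenzoate | COc1cc(C(=O)OCc2ccccc2)cc(OC)c1O | intermediate
5 | tert-butyl bromoacetate | CC(C)(C)OC(=O)CBr | starting material
6 | benzyl 4-(2-tert-butoxy-2-oxoethoxy)-3,5-dimethoxybenzoate | COc1cc(C(=O)OCc2ccccc2)cc(OC)c1OCC(=O)OC(C)(C)C | intermediate
7 | 2-{4-[(benzyloxy)carbonyl]-2,6-dimethoxyphenoxy}acetic acid | COc1cc(C(=O)OCc2ccccc2)cc(OC)c1OCC(=O)O | intermediate
8 | (4R)-4-benzyl-1,3-oxazolidin-2-one | O=C1N[C@H](Cc2ccccc2)CO1 | starting material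
9 | mixed anhydride of 7 and pivalic acid (not isolated) | COc1cc(C(=O)OCc2ccccc2)cc(OC)c1OCC(=O)OC(=O)C(C)(C)C | intermediate
10 | benzyl 4-{2-[(4R)-4-benzyl-2-oxo-1,3-oxazolidin-3-yl]-2-oxoethoxy}-3,5-dimethoxybenzoate | COc1cc(C(=O)OCc2ccccc2)cc(OC)c1OCC(=O)N1C(=O)OC[C@H]1Cc1ccccc1 | intermediate
11 | dibutylboron Z-enolate of 10: benzyl 4-{[(Z)-2-[(4R)-4-benzyl-2-oxo-1,3-oxazolidin-3-yl]-2-[(dibutylboranyl)oxy]ethenyl]oxy}-3,5-dimethoxybenzoate (not isolated) | CCCCB(CCCC)O/C(=C\Oc1c(OC)cc(cc1OC)C(=O)OCc1ccccc1)N1C(=O)OC[C@H]1Cc1ccccc1 | intermediate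
12 | O-dibutylboron aldolate of 13 (not isolated) | COc1cc(cc(OC)c1OCc1ccccc1)[C@H](OB(CCCC)CCCC)[C@@H](Oc1c(OC)cc(cc1OC)C(=O)OCc1ccccc1)C(=O)N1C(=O)OC[C@H]1Cc1ccccc1 | intermediate
13 | (4R)-4-benzyl-3-[(2R,3S)-3-[4-(benzyloxy)-3,5-dimethoxyphenyl]-2-{4-[(benzyloxy)carbonyl]-2,6-dimethoxyphenoxy}-3-hydroxypropanoyl]-1,3-oxazolidin-2-one | COc1cc(cc(OC)c1OCc1ccccc1)[C@H](O)[C@@H](Oc1c(OC)cc(cc1OC)C(=O)OCc1ccccc1)C(=O)N1C(=O)OC[C@H]1Cc1ccccc1 | intermediate
14 | benzyl 4-{[(1S,2S)-1-[4-(benzyloxy)-3,5-dimethoxyphenyl]-1,3-dihydroxypropan-2-yl]oxy}-3,5-dimethoxybenzoate | COc1cc(cc(OC)c1OCc1ccccc1)[C@H](O)[C@@H](Oc1c(OC)cc(cc1OC)C(=O)OCc1ccccc1)CO | intermediate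
15 | benzyl 4-{[(1S,2S)-1-[4-(benzyloxy)-3,5-dimethoxyphenyl]-3-[(tert-butyldimethylsilyl)oxy]-1-hydroxypropan-2-yl]oxy}-3,5-dimethoxybenzoate | COc1cc(cc(OC)c1OCc1ccccc1)[C@H](O)[C@@H](Oc1c(OC)cc(cc1OC)C(=O)OCc1ccccc1)CO[Si](C)(C)C(C)(C)C | intermediate
16 | benzyl 4-{[(2S)-1-[4-(benzyloxy)-3,5-dimethoxyphenyl]-3-[(tert-butyldimethylsilyl)oxy]-1-oxopropan-2-yl]oxy}-3,5-dimethoxybenzoate | COc1cc(cc(OC)c1OCc1ccccc1)C(=O)[C@@H](Oc1c(OC)cc(cc1OC)C(=O)OCc1ccccc1)CO[Si](C)(C)C(C)(C)C | intermediate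
17 | benzyl 4-{[(2S)-1-[4-(benzyloxy)-3,5-dimethoxyphenyl]-3-hydroxy-1-oxopropan-2-yl]oxy}-3,5-dimethoxybenzoate | COc1cc(cc(OC)c1OCc1ccccc1)C(=O)[C@@H](Oc1c(OC)cc(cc1OC)C(=O)OCc1ccccc1)CO | intermediate
18 | 4-{[(2S)-3-hydroxy-1-(4-hydroxy-3,5-dimethoxyphenyl)-1-oxopropan-2-yl]oxy}-3,5-dimethoxybenzoic acid | COc1cc(C(=O)[C@H](CO)Oc2c(OC)cc(C(=O)O)cc2OC)cc(OC)c1O | target

**Step count**
Total steps: 11. Longest linear sequence: 10 steps (3 → 4 → 6 → 7 → 10 → 13 → 14 → 15 → 16 → 17 → 18); the aldehyde branch (1 → 2) is one step.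

**Three steps most likely to fail, with fallbacks**

Step 6 (aldol). The boron enolate of the bulky 2,6-dimethoxyaryloxyacetyl imide may react sluggishly with the electron-rich, deactivated aldehyde 2, or retro-aldol may erode the yield. The fallback sets out from acid 7, which is condensed (EDC·HCl, DMAP, CH2Cl2, rt) with (R)-4-benzyl-1,3-thiazolidine-2-thione to give benzyl 4-{2-[(4R)-4-benzyl-2-sulfanylidene-1,3-thiazolidin-3-yl]-2-oxoethoxy}-3,5-dimethoxybenzoate F1. Its more reactive chlorotitanium enolate (TiCl4, iPr2NEt, N-methyl-2-pyrrolidone, CH2Cl2, −78 → 0 °C) should add to aldehyde 2 through the non-chelated transition state with the same syn sense. This gives benzyl 4-{[(1S,2R)-3-[(4R)-4-benzyl-2-sulfanylidene-1,3-thiazolidin-3-yl]-1-[4-(benzyloxy)-3,5-dimethoxyphenyl]-1-hydroxy-3-oxopropan-2-yl]oxy}-3,5-dimethoxybenzoate F2. The facial sense must be confirmed on F2, because a chelated pathway would invert C2. NaBH4 in THF/EtOH at 0 °C then removes the thiazolidinethione, and the fallback comes back to the route at diol 14.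

Step 7 (auxiliary removal). Aqueous borohydride may cause some retro-aldol, endocyclic opening of the oxazolidinone, or slow attack on the benzyl ester. The fallback sets out from 13: LiOH/H2O2 (THF/H2O, 0 °C) hydrolyses the imide to (2R,3S)-3-[4-(benzyloxy)-3,5-dimethoxyphenyl]-2-{4-[(benzyloxy)carbonyl]-2,6-dimethoxyphenoxy}-3-hydroxypropanoic acid F3. BH3·THF (0 °C → rt) then reduces the free carboxylic acid chemoselectively, leaving the benzyl benzoate, and the fallback comes back to the route at diol 14.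

Step 11 (hydrogenolysis next to the ketone). The aryl ketone could be over-reduced or the α-aryloxy C–O bond cleaved on palladium. The fallback sets out from 15 and removes both benzyl groups before the ketone exists (H2, 10% Pd/C, EtOAc, rt). This gives 4-{[(1S,2S)-3-[(tert-butyldimethylsilyl)oxy]-1-hydroxy-1-(4-hydroxy-3,5-dimethoxyphenyl)propan-2-yl]oxy}-3,5-dimethoxybenzoic acid F4. DDQ (1,4-dioxane, rt) then oxidises the para-hydroxybenzylic alcohol chemoselectively to 4-{[(2S)-3-[(tert-butyldimethylsilyl)oxy]-1-(4-hydroxy-3,5-dimethoxyphenyl)-1-oxopropan-2-yl]oxy}-3,5-dimethoxybenzoic acid F5. HF·pyridine in THF at 0 °C removes the silyl group, and the fallback comes back to the route at target 18.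

**Further compounds**
F1 | step 6 | benzyl 4-{2-[(4R)-4-benzyl-2-sulfanylidene-1,3-thiazolidin-3-yl]-2-oxoethoxy}-3,5-dimethoxybenzoate | COc1cc(C(=O)OCc2ccccc2)cc(OC)c1OCC(=O)N1C(=S)SC[C@H]1Cc1ccccc1
F2 | step 6 | benzyl 4-{[(1S,2R)-3-[(4R)-4-benzyl-2-sulfanylidene-1,3-thiazolidin-3-yl]-1-[4-(benzyloxy)-3,5-dimethoxyphenyl]-1-hydroxy-3-oxopropan-2-yl]oxy}-3,5-dimethoxybenzoate | COc1cc(cc(OC)c1OCc1ccccc1)[C@H](O)[C@@H](Oc1c(OC)cc(cc1OC)C(=O)OCc1ccccc1)C(=O)N1C(=S)SC[C@H]1Cc1ccccc1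
F3 | step 7 | (2R,3S)-3-[4-(benzyloxy)-3,5-dimethoxyphenyl]-2-{4-[(benzyloxy)carbonyl]-2,6-dimethoxyphenoxy}-3-hydroxypropanoic acid | COc1cc(cc(OC)c1OCc1ccccc1)[C@H](O)[C@@H](Oc1c(OC)cc(cc1OC)C(=O)OCc1ccccc1)C(=O)O
F4 | step 11 | 4-{[(1S,2S)-3-[(tert-butyldimethylsilyl)oxy]-1-hydroxy-1-(4-hydroxy-3,5-dimethoxyphenyl)propan-2-yl]oxy}-3,5-dimethoxybenzoic acid | COc1cc(cc(OC)c1O)[C@H](O)[C@@H](Oc1c(OC)cc(cc1OC)C(=O)O)CO[Si](C)(C)C(C)(C)C
F5 | step 11 | 4-{[(2S)-3-[(tert-butyldimethylsilyl)oxy]-1-(4-hydroxy-3,5-dimethoxyphenyl)-1-oxopropan-2-yl]oxy}-3,5-dimethoxybenzoic acid | COc1cc(cc(OC)c1O)C(=O)[C@@H](Oc1c(OC)cc(cc1OC)C(=O)O)CO[Si](C)(C)C(C)(C)C
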